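Everything rests on growing ring B onto the ring A oxygen instead of coupling two crowded arenes. Ring B shows a C2 hydroxyl meta to the C4 methoxyl and next to the ether carbon C1, the pattern left by a vinylketene and an ynol ether. Irradiation of a (Z)-α-bromo-β-aryloxyvinyl diazomethyl ketone, whose aryloxy group is benzyl-protected ring A, triggers Wolff rearrangement. The vinylketene takes up methoxyacetylene and closes ring B as the C2 phenol with bromine at C6, in one operation. The tetra-ortho-substituted ether therefore comes from an oxa-Michael addition. Borylation at C6, Suzuki coupling with a 2-bromo-3-arylindenone (rings C and D) and one BCl3 debenzylation finish the synthesis.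

Key step: step 6

Assumption: the target has no stereocentre and its hindered aryl axes are not defined in the given structure, so no axial control is planned; the five starting materials are taken as catalogue compounds.

Step 1
Reactants: 1 methyl 2,6-dihydroxy-4-methylbenzoate
Product: 2 methyl 2-(benzyloxy)-6-hydroxy-4-methylbenzoate
Conditions: BnBr (1.0 equiv), K2CO3, acetone, reflux
Reagents that add atoms: benzyl bromide, BrCc1ccccc1
Why: Williamson ether synthesis with one equivalent of halide: after the first alkylation the remaining hydroxyl is held in a strong hydrogen bond to the ester carbonyl and reacts much more slowly, so the monoether should dominate.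

Step 2
Reactants: 2 methyl 2-(benzyloxy)-6-hydroxy-4-methylbenzoate; 3 but-3-yn-2-one
Product: 4 methyl 2-(benzyloxy)-4-methyl-6-{[(1E)-3-oxobut-1-en-1-yl]oxy}benzoate
Conditions: DABCO (10 mol %), CH2Cl2, 0 °C to rt
Reagents that add atoms: none
Why: Amine-catalysed oxa-Michael addition of a phenol to an ynone, which tolerates the ortho substituents of ring A because the C–O bond forms at an unhindered sp carbon, and which normally delivers the E enol ether.

Step 3
Reactants: 4 methyl 2-(benzyloxy)-4-methyl-6-{[(1E)-3-oxobut-1-en-1-yl]oxy}benzoate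
Product: 6 methyl 2-(benzyloxy)-6-{[(1Z)-2-bromo-3-oxobut-1-en-1-yl]oxy}-4-methylbenzoate, via dibromide 5 (not isolated)
Conditions: Br2 (1.0 equiv), CH2Cl2, −78 to −20 °C; then Et3N, −20 °C to rt
Reagents that add atoms: bromine, BrBr
Why: Bromination–dehydrobromination of a β-oxy enone: Br2 adds to the enol-ether-type C=C faster than it substitutes ring A, whose two free positions are each flanked by two substituents, and Et3N then removes HBr from 5 to give the more stable Z isomer with aryloxy trans to acetyl.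

Step 4
Reactants: 6 methyl 2-(benzyloxy)-6-{[(1Z)-2-bromo-3-oxobut-1-en-1-yl]oxy}-4-methylbenzoate
Product: 9 methyl 2-(benzyloxy)-6-{[(1Z)-2-bromo-4-diazo-3-oxobut-1-en-1-yl]oxy}-4-methylbenzoate, via lithium enolate 7 (not isolated), via trifluoroacetyl diketone 8 (not isolated)
Conditions: LiN(SiMe3)2 (1.05 equiv), THF, −78 °C; CF3CO2CH2CF3, −78 °C; aq HCl work-up; then MsN3, Et3N, H2O (1 equiv), MeCN, rt
Reagents that add atoms: methanesulfonyl azide, CS(=O)(=O)N=[N+]=[N-]; 2,2,2-trifluoroethyl trifluoroacetate, O=C(OCC(F)(F)F)C(F)(F)F (its CF3CO group stays only in 8)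
Why: Detrifluoroacetylative (Regitz-type deacylative) diazo transfer, the standard entry to α,β-unsaturated diazomethyl ketones: enolate 7 is acylated at carbon, diketone 8 accepts N2 from the sulfonyl azide and sheds the trifluoroacetyl group, and the dipolar cycloaddition to the C=C bond that troubles acylation of diazomethane with enoyl chlorides is avoided.

Step 5
Reactants: 10 chloroacetaldehyde dimethyl acetal
Product: 13 methoxyacetylene, via chloro enol ether 11 (not isolated), via sodium methoxyacetylide 12 (not isolated)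
Conditions: NaNH2 (3 equiv), liq. NH3, −33 °C; NH3 evaporated; cold brine; distilled into cold ClCH2CH2Cl
Reagents that add atoms: none
Why: Double base-induced elimination (loss of MeOH, then of HCl) of a chloroacetal with sodium amide, the classical preparation of alkoxyacetylenes, in which the third equivalent of base holds the product as acetylide 12 until the cold aqueous quench.

Step 6
Reactants: 9 methyl 2-(benzyloxy)-6-{[(1Z)-2-bromo-4-diazo-3-oxobut-1-en-1-yl]oxy}-4-methylbenzoate; 13 methoxyacetylene
Product: 18 methyl 2-(benzyloxy)-6-(2-bromo-6-hydroxy-4-methoxyphenoxy)-4-methylbenzoate, via vinylketene 14 (not isolated), via vinylcyclobutenone 15 (not isolated), via dienylketene 16 (not isolated), via cyclohexadienone 17 (not isolated)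
Conditions: 13 (5 equiv), ClCH2CH2Cl, hv (Pyrex-filtered medium-pressure Hg lamp, λ > 300 nm), pressure-rated tube or FEP flow coil, 15 °C; then 80 °C
Reagents that add atoms: none
Why: Light of λ > 300 nm expels N2 from 9 with 1,2-shift of the bromovinyl group (photochemical Wolff rearrangement, which moves C6 from C2 to C5 and so also makes C5–C6) and gives vinylketene 14, while the vinyl C–Br bond and the benzyl ether, which absorb at shorter wavelength, are spared. The nucleophilic CH carbon of 13 attacks the ketene carbon C2, and the [2+2] cycloaddition closes 4-vinylcyclobutenone 15 (bonds C2–C3 and C4–C5). On warming, 15 opens in a four-electron electrocyclic reaction to dienylketene 16, ring B is closed by six-electron electrocyclisation between C1 and C2, and cyclohexadienone 17 tautomerises to phenol 18. This is the diazoketone variant of the Danheiser benzannulation, known for unsaturated diazoketones and alkoxyacetylenes, and methoxyacetylene has no β-hydrogen for a retro-ene loss at 80 °C. The transient stereocentres of 15 and 17 vanish on aromatisation, so no stereocontrol is needed. The selectivity needed is regiochemical: the polarity match of ketene carbon and ynol ether CH puts the methoxyl meta to the new hydroxyl, bromine (C6) and aryloxy (C1) are fixed by the vinyl unit, and the Z geometry of 9 keeps hydrogen, not aryloxy, on the inner side of the closing triene.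

Step 7
Reactants: 18 methyl 2-(benzyloxy)-6-(2-bromo-6-hydroxy-4-methoxyphenoxy)-4-methylbenzoate
Product: 19 methyl 2-(benzyloxy)-6-[2-(benzyloxy)-6-bromo-4-methoxyphenoxy]-4-methylbenzoate
Conditions: BnBr, K2CO3, DMF, rt
Reagents that add atoms: benzyl bromide, BrCc1ccccc1
Why: Williamson ether synthesis on the only free phenol, which masks the acidic OH before the two palladium-catalysed steps with a group that leaves together with the other benzyl ethers.

Step 8
Reactants: 19 methyl 2-(benzyloxy)-6-[2-(benzyloxy)-6-bromo-4-methoxyphenoxy]-4-methylbenzoate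
Product: 20 methyl 2-(benzyloxy)-6-[2-(benzyloxy)-4-methoxy-6-(4,4,5,5-tetramethyl-1,3,2-dioxaborolan-2-yl)phenoxy]-4-methylbenzoate
Conditions: B2pin2, Pd(dppf)Cl2 (5 mol %), KOAc, 1,4-dioxane, 90 °C
Reagents that add atoms: bis(pinacolato)diboron, CC1(C)OB(OC1(C)C)B1OC(C)(C)C(C)(C)O1
Why: Miyaura borylation of an aryl bromide that has only one ortho substituent, with KOAc being too weak a base to touch the hindered methyl ester or to start homocoupling.

Step 9
Reactants: 21 orcinol (5-methylbenzene-1,3-diol)
Product: 22 2-iodo-5-methylbenzene-1,3-diol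
Conditions: I2, NaHCO3, H2O/THF, 0 °C to rt
Reagents that add atoms: iodine, II
Why: Electrophilic aromatic iodination of a resorcinol in aqueous bicarbonate, which goes to the position between the two hydroxyls as with resorcinol itself, the other two free positions being further crowded by the methyl group.

Step 10
Reactants: 22 2-iodo-5-methylbenzene-1,3-diol
Product: 23 1,3-bis(benzyloxy)-2-iodo-5-methylbenzene
Conditions: BnBr (2.3 equiv), K2CO3, DMF, 50 °C
Reagents that add atoms: benzyl bromide, BrCc1ccccc1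
Why: Double Williamson ether synthesis, with benzyl chosen so that ring D is unmasked in the final global debenzylation.

Step 11
Reactants: 24 5,7-dimethoxy-2,3-dihydro-1H-inden-1-one
Product: 25 7-hydroxy-5-methoxy-2,3-dihydro-1H-inden-1-one
Conditions: BCl3 (1.2 equiv), CH2Cl2, −78 to 0 °C; H2O
Reagents that add atoms: none
Why: Chelation-controlled Lewis acid demethylation: boron is held between the ketone oxygen and the peri C7 methoxy oxygen, so only that methyl group is lost and the C5 methoxyl, the later C6 methoxyl of the indenone, survives.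

Step 12
Reactants: 25 7-hydroxy-5-methoxy-2,3-dihydro-1H-inden-1-one
Product: 26 7-(benzyloxy)-5-methoxy-2,3-dihydro-1H-inden-1-one
Conditions: BnBr, K2CO3, DMF, 60 °C
Reagents that add atoms: benzyl bromide, BrCc1ccccc1
Why: Williamson ether synthesis, in which gentle heating overcomes the hydrogen bond of the phenol to the ketone.

Step 13
Reactants: 23 1,3-bis(benzyloxy)-2-iodo-5-methylbenzene; 26 7-(benzyloxy)-5-methoxy-2,3-dihydro-1H-inden-1-one
Product: 30 4-(benzyloxy)-3-[2,6-bis(benzyloxy)-4-methylphenyl]-6-methoxy-1H-indene, via aryllithium 27 (not isolated), via arylcerium dichloride 28 (not isolated), via tertiary indanol 29 (not isolated)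
Conditions: 23, n-BuLi, THF, −78 °C; anhydrous CeCl3, −78 °C; 26, −78 to 0 °C; dilute aq HCl; then p-TsOH (5 mol %), CH2Cl2, rt
Reagents that add atoms: none
Why: Iodine–lithium exchange, transmetalation to cerium and 1,2-addition of the weakly basic organocerium reagent 28, which suppresses enolisation of the indanone, followed by acid-catalysed E1 dehydration of the doubly benzylic carbinol 29, so that the ketone carbon next to the benzyloxy group becomes C3 of the later indenone without regiochemical ambiguity.

Step 14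
Reactants: 30 4-(benzyloxy)-3-[2,6-bis(benzyloxy)-4-methylphenyl]-6-methoxy-1H-indene
Product: 31 4-(benzyloxy)-3-[2,6-bis(benzyloxy)-4-methylphenyl]-2-bromo-6-methoxy-1H-indene
Conditions: NBS (1.0 equiv), CH2Cl2, −78 to −20 °C, dark
Reagents that add atoms: N-bromosuccinimide, O=C1CCC(=O)N1Br
Why: Electrophilic bromination–deprotonation (vinylic substitution) of an indene: the C2=C3 bond is held coplanar with ring C and is a cyclic 2,4-dialkoxystyrene, so C2 should be clearly more nucleophilic than the free positions of ring D, and one equivalent of NBS at low temperature in the dark should stop at the vinyl bromide.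

Step 15
Reactants: 31 4-(benzyloxy)-3-[2,6-bis(benzyloxy)-4-methylphenyl]-2-bromo-6-methoxy-1H-indene
Product: 33 4-(benzyloxy)-3-[2,6-bis(benzyloxy)-4-methylphenyl]-2-bromo-6-methoxy-1H-inden-1-one, via indenyl hydroperoxide 32 (not isolated)
Conditions: Cs2CO3 (30 mol %), O2 (1 atm), DMSO/THF, rt
Reagents that add atoms: dioxygen, O=O
Why: Base-catalysed autoxidation of the doubly activated (benzylic, allylic) C1 methylene, known for fluorenes and 2,3-disubstituted indenes: 31 is deprotonated and takes up O2 at the unhindered C1, and hydroperoxide 32 loses water in a Kornblum–DeLaMare-type elimination, while benzyl ethers and aryl methyl groups are not acidic enough to react.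

Step 16
Reactants: 20 methyl 2-(benzyloxy)-6-[2-(benzyloxy)-4-methoxy-6-(4,4,5,5-tetramethyl-1,3,2-dioxaborolan-2-yl)phenoxy]-4-methylbenzoate; 33 4-(benzyloxy)-3-[2,6-bis(benzyloxy)-4-methylphenyl]-2-bromo-6-methoxy-1H-inden-1-one
Product: 34 pentabenzyl ascomindone B, methyl 2-(benzyloxy)-6-[2-(benzyloxy)-6-{4-(benzyloxy)-3-[2,6-bis(benzyloxy)-4-methylphenyl]-6-methoxy-1-oxo-1H-inden-2-yl}-4-methoxyphenoxy]-4-methylbenzoate
Conditions: Pd(OAc)2 (5 mol %), SPhos (10 mol %), K3PO4, toluene/H2O, 80 °C
Reagents that add atoms: none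
Why: Suzuki–Miyaura coupling of an α-bromo enone, an activated partner for oxidative addition, with a boronate that has a single ortho substituent, using the bulky electron-rich ligand SPhos that is made for crowded couplings.

Step 17
Reactants: 34 pentabenzyl ascomindone B
Product: 35 ascomindone B
Conditions: BCl3 (10 equiv), C6HMe5 (15 equiv), CH2Cl2, −78 to −40 °C; aq work-up
Reagents that add atoms: none
Why: Lewis acid debenzylation with BCl3 and pentamethylbenzene as non-basic benzyl cation scavenger, which cleaves all five aryl benzyl ethers at low temperature and leaves untouched the two aryl methyl ethers (neither is next to a carbonyl group), the methyl ester, the diaryl ether and the indenone C=C bond that hydrogenolysis would endanger.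

Compound list
1 | methyl 2,6-dihydroxy-4-methylbenzoate | COC(=O)c1c(O)cc(C)cc1O | starting material
2 | methyl 2-(benzyloxy)-6-hydroxy-4-methylbenzoate | COC(=O)c1c(O)cc(C)cc1OCc1ccccc1 | intermediate
3 | but-3-yn-2-one | CC(=O)C#C | starting material
4 | methyl 2-(benzyloxy)-4-methyl-6-{[(1E)-3-oxobut-1-en-1-yl]oxy}benzoate | CC(=O)/C=C/Oc1cc(C)cc(OCc2ccccc2)c1C(=O)OC | intermediate
5 | methyl 2-(benzyloxy)-6-(1,2-dibromo-3-oxobutoxy)-4-methylbenzoate (racemic diastereomer mixture, both centres destroyed in the same flask) | CC(=O)C(Br)C(Br)Oc1cc(C)cc(OCc2ccccc2)c1C(=O)OC | intermediate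
6 | methyl 2-(benzyloxy)-6-{[(1Z)-2-bromo-3-oxobut-1-en-1-yl]oxy}-4-methylbenzoate | CC(=O)/C(Br)=C/Oc1cc(C)cc(OCc2ccccc2)c1C(=O)OC | intermediate
7 | lithium enolate of 6 (cross-conjugated dienolate, Z bromovinyl unit kept) | C=C(O[Li])/C(Br)=C/Oc1cc(C)cc(OCc2ccccc2)c1C(=O)OC | intermediate
8 | methyl 2-(benzyloxy)-6-{[(1Z)-2-bromo-6,6,6-trifluoro-3,5-dioxohex-1-en-1-yl]oxy}-4-methylbenzoate | O=C(CC(=O)C(F)(F)F)/C(Br)=C/Oc1cc(C)cc(OCc2ccccc2)c1C(=O)OC | intermediate
9 | methyl 2-(benzyloxy)-6-{[(1Z)-2-bromo-4-diazo-3-oxobut-1-en-1-yl]oxy}-4-methylbenzoate | [N-]=[N+]=CC(=O)/C(Br)=C/Oc1cc(C)cc(OCc2ccccc2)c1C(=O)OC | intermediate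
10 | chloroacetaldehyde dimethyl acetal | COC(CCl)OC | starting material
11 | 1-chloro-2-methoxyethene (E/Z mixture) | COC=CCl | intermediate
12 | sodium methoxyacetylide | [Na+].[C-]#COC | intermediate
13 | methoxyacetylene | COC#C | intermediate
14 | vinylketene, methyl 2-(benzyloxy)-6-{[(1Z)-2-bromo-4-oxobuta-1,3-dien-1-yl]oxy}-4-methylbenzoate | O=C=C/C(Br)=C/Oc1cc(C)cc(OCc2ccccc2)c1C(=O)OC | intermediate
15 | vinylcyclobutenone, methyl 2-(benzyloxy)-6-{[(Z)-2-bromo-2-(2-methoxy-4-oxocyclobut-2-en-1-yl)ethenyl]oxy}-4-methylbenzoate (racemic) | COC1=CC(=O)C1/C(Br)=C/Oc1cc(C)cc(OCc2ccccc2)c1C(=O)OC | intermediate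
16 | dienylketene, methyl 2-(benzyloxy)-6-{[(1Z,3E)-2-bromo-4-methoxy-6-oxohexa-1,3,5-trien-1-yl]oxy}-4-methylbenzoate | O=C=C/C(OC)=C\C(Br)=C\Oc1cc(C)cc(OCc2ccccc2)c1C(=O)OC | intermediate
17 | cyclohexadienone, methyl 2-(benzyloxy)-6-[(2-bromo-4-methoxy-6-oxocyclohexa-2,4-dien-1-yl)oxy]-4-methylbenzoate (racemic) | COC1=CC(=O)C(Oc2cc(C)cc(OCc3ccccc3)c2C(=O)OC)C(Br)=C1 | intermediate
18 | methyl 2-(benzyloxy)-6-(2-bromo-6-hydroxy-4-methoxyphenoxy)-4-methylbenzoate | COC(=O)c1c(OCc2ccccc2)cc(C)cc1Oc1c(O)cc(OC)cc1Br | intermediate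
19 | methyl 2-(benzyloxy)-6-[2-(benzyloxy)-6-bromo-4-methoxyphenoxy]-4-methylbenzoate | COC(=O)c1c(OCc2ccccc2)cc(C)cc1Oc1c(OCc2ccccc2)cc(OC)cc1Br | intermediate
20 | methyl 2-(benzyloxy)-6-[2-(benzyloxy)-4-methoxy-6-(4,4,5,5-tetramethyl-1,3,2-dioxaborolan-2-yl)phenoxy]-4-methylbenzoate | COC(=O)c1c(OCc2ccccc2)cc(C)cc1Oc1c(OCc2ccccc2)cc(OC)cc1B1OC(C)(C)C(C)(C)O1 | intermediate
21 | orcinol (5-methylbenzene-1,3-diol) | Cc1cc(O)cc(O)c1 | starting material
22 | 2-iodo-5-methylbenzene-1,3-diol | Cc1cc(O)c(I)c(O)c1 | intermediate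
23 | 1,3-bis(benzyloxy)-2-iodo-5-methylbenzene | Cc1cc(OCc2ccccc2)c(I)c(OCc2ccccc2)c1 | intermediate
24 | 5,7-dimethoxy-2,3-dihydro-1H-inden-1-one | COc1cc2c(c(OC)c1)C(=O)CC2 | starting material
25 | 7-hydroxy-5-methoxy-2,3-dihydro-1H-inden-1-one | COc1cc(O)c2c(c1)CCC2=O | intermediate
26 | 7-(benzyloxy)-5-methoxy-2,3-dihydro-1H-inden-1-one | COc1cc(OCc2ccccc2)c2c(c1)CCC2=O | intermediate
27 | [2,6-bis(benzyloxy)-4-methylphenyl]lithium | [Li]c1c(OCc2ccccc2)cc(C)cc1OCc1ccccc1 | intermediate
28 | [2,6-bis(benzyloxy)-4-methylphenyl]cerium dichloride | Cl[Ce](Cl)c1c(OCc2ccccc2)cc(C)cc1OCc1ccccc1 | intermediate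
29 | 7-(benzyloxy)-1-[2,6-bis(benzyloxy)-4-methylphenyl]-5-methoxy-2,3-dihydro-1H-inden-1-ol (racemic) | COc1cc(OCc2ccccc2)c2c(c1)CCC2(O)c1c(OCc2ccccc2)cc(C)cc1OCc1ccccc1 | intermediate
30 | 4-(benzyloxy)-3-[2,6-bis(benzyloxy)-4-methylphenyl]-6-methoxy-1H-indene | COc1cc(OCc2ccccc2)c2c(c1)CC=C2c1c(OCc2ccccc2)cc(C)cc1OCc1ccccc1 | intermediate
31 | 4-(benzyloxy)-3-[2,6-bis(benzyloxy)-4-methylphenyl]-2-bromo-6-methoxy-1H-indene | COc1cc(OCc2ccccc2)c2c(c1)CC(Br)=C2c1c(OCc2ccccc2)cc(C)cc1OCc1ccccc1 | intermediate
32 | 4-(benzyloxy)-3-[2,6-bis(benzyloxy)-4-methylphenyl]-2-bromo-1-hydroperoxy-6-methoxy-1H-indene (racemic) | COc1cc(OCc2ccccc2)c2c(c1)C(OO)C(Br)=C2c1c(OCc2ccccc2)cc(C)cc1OCc1ccccc1 | intermediate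
33 | 4-(benzyloxy)-3-[2,6-bis(benzyloxy)-4-methylphenyl]-2-bromo-6-methoxy-1H-inden-1-one | COc1cc(OCc2ccccc2)c2c(c1)C(=O)C(Br)=C2c1c(OCc2ccccc2)cc(C)cc1OCc1ccccc1 | intermediate
34 | pentabenzyl ascomindone B | COC(=O)c1c(OCc2ccccc2)cc(C)cc1Oc1c(OCc2ccccc2)cc(OC)cc1C1=C(c2c(OCc3ccccc3)cc(C)cc2OCc2ccccc2)c2c(OCc3ccccc3)cc(OC)cc2C1=O | intermediate
35 | ascomindone B | COC(=O)c1c(O)cc(C)cc1Oc1c(O)cc(OC)cc1C1=C(c2c(O)cc(C)cc2O)c2c(O)cc(OC)cc2C1=O | target

Total step count: 17. Longest linear sequence: 9 steps (steps 1, 2, 3, 4, 6, 7, 8, 16, 17).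

Steps most likely to fail

1. Step 6.
- **What may go wrong:** photolysis may divert into C–Br homolysis or other carbene pathways. The vinylketene may dimerise or be intercepted by phenol already formed. The volatile alkyne may be lost before the [2+2] step.
- **Fallback:** it sets out from 2 and comes back at 18, and brings ring B in ready-made. Phenol 2 displaces fluoride from 3-bromo-2-fluoro-5-methoxybenzaldehyde F1 in a nucleophilic aromatic substitution activated by the ortho formyl group (K2CO3, DMF, 90 °C). This gives methyl 2-(benzyloxy)-6-(2-bromo-6-formyl-4-methoxyphenoxy)-4-methylbenzoate F2. Baeyer–Villiger oxidation (mCPBA, CH2Cl2, rt) gives methyl 2-(benzyloxy)-6-[2-bromo-6-(formyloxy)-4-methoxyphenoxy]-4-methylbenzoate F3. Mild methanolysis (catalytic K2CO3, MeOH, 0 °C) then frees the C2 phenol, which is 18.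

2. Step 16.
- **What may go wrong:** transmetalation at the crowded C2 position of the indenone may be slow. That leaves time for protodeboronation of the boronate and for base-induced decay or hydrodebromination of the bromo enone.
- **Fallback:** it sets out from 19 and comes back at 34, and gives up boron and aqueous base. Bromide 19 is stannylated (Me3SnSnMe3, Pd(PPh3)4, toluene, 100 °C) to methyl 2-(benzyloxy)-6-[2-(benzyloxy)-4-methoxy-6-(trimethylstannyl)phenoxy]-4-methylbenzoate F4. F4 is joined to 33 in a copper-assisted Stille coupling under neutral conditions (Pd2(dba)3, AsPh3, CuI, DMF, 60 °C), a reliable process for α-halo enones, to give 34.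

3. Step 13.
- **What may go wrong:** the ketone may be enolised, or addition may simply not occur, because of the clash between the di-ortho-substituted nucleophile and the peri benzyloxy group.
- **Fallback:** it sets out from 26 and 23 and comes back at 30, and makes the C3–aryl bond by cross-coupling instead of carbonyl addition. Ketone 26 is converted (LiN(SiMe3)2, PhNTf2, THF, −78 °C to rt) into 4-(benzyloxy)-6-methoxy-1H-inden-3-yl trifluoromethanesulfonate F5. Iodide 23 is converted (n-BuLi, B(OiPr)3, THF, −78 °C; aq acid) into [2,6-bis(benzyloxy)-4-methylphenyl]boronic acid F6. Suzuki–Miyaura coupling of the two (Pd(OAc)2, SPhos, K3PO4, toluene/H2O, 80 °C) gives 30 directly.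

Further compounds
F1 | step 6 | 3-bromo-2-fluoro-5-methoxybenzaldehyde | COc1cc(Br)c(F)c(C=O)c1
F2 | step 6 | methyl 2-(benzyloxy)-6-(2-bromo-6-formyl-4-methoxyphenoxy)-4-methylbenzoate | COC(=O)c1c(OCc2ccccc2)cc(C)cc1Oc1c(C=O)cc(OC)cc1Br
F3 | step 6 | methyl 2-(benzyloxy)-6-[2-bromo-6-(formyloxy)-4-methoxyphenoxy]-4-methylbenzoate | COC(=O)c1c(OCc2ccccc2)cc(C)cc1Oc1c(OC=O)cc(OC)cc1Br
F4 | step 16 | methyl 2-(benzyloxy)-6-[2-(benzyloxy)-4-methoxy-6-(trimethylstannyl)phenoxy]-4-methylbenzoate | COC(=O)c1c(OCc2ccccc2)cc(C)cc1Oc1c(OCc2ccccc2)cc(OC)cc1[Sn](C)(C)C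
F5 | step 13 | 4-(benzyloxy)-6-methoxy-1H-inden-3-yl trifluoromethanesulfonate | COc1cc(OCc2ccccc2)c2c(c1)CC=C2OS(=O)(=O)C(F)(F)F
F6 | step 13 | [2,6-bis(benzyloxy)-4-methylphenyl]boronic acid | Cc1cc(OCc2ccccc2)c(B(O)O)c(OCc2ccccc2)c1
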